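(The data were generated by integration for substances that don't exist, noise included.)

The pitfall was to count the coupling partner once. You asked for a quick number, and your hunch was that slow feeding costs target.

| flask | substrate | fresh partner | coupling partner | remark | time |
|---|---|---|---|---|---|
| alpha | 20 mM | 40 mM | 50 mM | run made earlier |  |
| eta | 20 mM | 60 mM | 50 mM | run made earlier |  |
| amber | 20 mM | 40.0 mM | 50.0 mM (fed, over 30 min) | all else is in the flask from the start; the feed brings no volume worth counting | 40 min |
| ochre | 20 mM (fed, over 30 min) | 40.0 mM | 50.0 mM | all else is in the flask from the start; the feed brings no volume worth counting | 40 min |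
| red | 20 mM | 40.0 mM | 50.0 mM | everything together at the start | 40 min |

| run | time / min | target / % |
|---|---|---|
| alpha | 1.50 | 2.9 |
| alpha | 5.00 | 22.9 |
| alpha | 8.00 | 38.3 |
| alpha | 12.0 | 51.7 |
| alpha | 20.0 | 69.1 |
| alpha | 25.0 | 73.4 |
| eta | 0.667 | 2.8 |
| eta | 1.33 | 4.9 |
| eta | 2.00 | 9.5 |
| eta | 2.50 | 13.5 |
| eta | 3.00 | 14.9 |
| eta | 4.00 | 24.1 |

(standard deviation of a reading: 1 percentage point)

- percent here means substrate units held: one side product counts as two
- what may be going on: coupling partner + fresh partner -> second intermediate; substrate + open intermediate -> side product; open intermediate + second intermediate -> target; substrate + coupling partner -> open intermediate; substrate <-> dormant form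

1. which flask leads in amount of target, in percent of the substrate charged ("all alike" within 1.5 percentage points) (amber / ochre / red / all alike)
2. how much target is there at the end, in percent of the substrate charged: amber
3. how much target is there at the end, in percent of the substrate charged: ochre
4. how much target is there at the end, in percent of the substrate charged: red

The proposed steps were these. Substrate with coupling partner gives open intermediate. Coupling partner with fresh partner gives second intermediate. Those two intermediates give target. Substrate with open intermediate gives side product, and substrate also sits reversibly in dormant form. So each target takes two coupling partners. Per substrate charged, 0.500 remains beyond those two; I called this the coupling margin. I treated it as the small term and reckoned only what draws on it.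

Second intermediate left idle draws on the margin. Eta, richer in fresh partner, reached 24.1 % by 4.00 min, while alpha needed 5.00 min for 22.9 %. The spare fresh partner is 1.00 per substrate, twice the margin, so second intermediate could overdraw it. In ochre, coupling partner stands with fresh partner before the substrate arrives. I therefore expected coupling partner to become the limiting reagent in ochre, and I put ochre behind red.

The forecast stood at 42 % for amber, 70 % for ochre and 78 % for red. It ended: “Red leads narrowly over ochre.”

Amber gave 34.9 %, ochre 55.6 % and red 82.2 %, so red led.

    coupling partner + fresh partner → second intermediate (k = 0.129 M⁻¹ s⁻¹)
    substrate + open intermediate → side product (k = 0.456 M⁻¹ s⁻¹)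
    open intermediate + second intermediate → target (k = 0.0922 M⁻¹ s⁻¹)
    substrate + coupling partner → open intermediate (k = 1.62 M⁻¹ s⁻¹)
    substrate ⇌ dormant form (K = 0.800, k = 0.00108 s⁻¹)

Ochre held 25.2 mM of second intermediate at 40.0 min, with 0.0340 % of its coupling partner left. Per substrate charged, that idle second intermediate is 1.26, more than the margin. It caps ochre at 62.0 %, above the 55.6 % it reached. The neighbour of amber with 12 mM of coupling partner has a margin of −1.40 and a cap of 30.0 %, and it ended at 2.84 %.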